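**Plan**

1. Retrosynthesis: the C15 acid goes back to a silyl ether and C1–C2 to an alkene, then the ring-fusion bond C5–C10 is cut. C5 and C10 lie opposite each other in the ten-membered carbocycle C1–C10, so this one bond closes ring A and ring B together while C5 stays sp2 (C5=C6); the precursor is the ten-membered dienyl triflate 33.
2. The ten-membered ring is cut at C2–C3 (anionic oxy-Cope) and C4–C19 (enolate methylation) to a ring-B cyclohexanol with a 1-(hydroxymethyl)vinyl group on C5 and a vinyl group on C10. That is cut at C4–C5, C10–C1 and C9–C11 to (S)-3,4-dimethylcyclohexenone, a C11–C15 bromide, an α-seleno acetaldehyde and a 2-bromoallyl ether.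
3. Forward: ring B first (enone 12); side chain and C1–C2 by conjugate addition/aldol; C3–C4–C18 by 1,2-addition; ring expansion to the ten-membered ring (step 16); triflate; transannular Heck closure of rings A and B (step 18); diimide, desilylation, oxidation.
4. Stereochemistry: C13 from desymmetrisation of 3-methylglutaric anhydride; C8 from an organocatalytic Michael addition; C9 from cuprate addition anti to the C8 methyl; C4 from peripheral methylation of the oxy-Cope enolate, whose planar chirality is relayed from C5/C10 of the cyclohexanol; (E)-C1=C10 from the chair Cope; C10 from the chair-like fold of C5–C10 in the Heck step.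

Key step: step 18

Remark: halimane numbers are used for all intermediates; α/β refer to the orientation in which the C20 methyl on C9 is β, so the target has 8β-CH3, 9α-side chain, 10α-H, 4α-CH2OAc and 4β-CH3.
Remark: (DHQD)2AQN in step 1 and the (R)-prolinol ether in step 6 are assumed to give the (S)-configured products 2 and 9; both catalysts have commercial antipodes if the sense of induction is the opposite.

**Route**

Step 1
Reactants: 1 3-methylglutaric anhydride
Product: 2 (S)-5-methoxy-3-methyl-5-oxopentanoic acid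
Conditions: MeOH (10 equiv), (DHQD)2AQN (10 mol %), Et2O, −40 °C
Reagents that add atoms: methanol CO
Why: Cinchona-alkaloid-catalysed enantioselective alcoholysis of the meso anhydride, in which the catalyst activates MeOH toward one of the two enantiotopic carbonyl groups, sets C13.

Step 2
Reactants: 2 (S)-5-methoxy-3-methyl-5-oxopentanoic acid
Product: 3 methyl (S)-5-hydroxy-3-methylpentanoate
Conditions: BH3·SMe2, THF, 0 °C to rt; MeOH quench
Reagents that add atoms: none
Why: Chemoselective borane reduction of a carboxylic acid in the presence of a methyl ester gives the C15 alcohol.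

Step 3
Reactants: 3 methyl (S)-5-hydroxy-3-methylpentanoate
Product: 4 methyl (S)-5-(tert-butyldiphenylsilyloxy)-3-methylpentanoate
Conditions: t-BuPh2SiCl, imidazole, DMF, rt
Reagents that add atoms: tert-butyl(chloro)diphenylsilane CC(C)(C)[Si](Cl)(c1ccccc1)c1ccccc1
Why: Silyl ether protection of the primary alcohol; the TBDPS group should survive the organometallic, strongly basic and mild fluoride steps up to step 20.

Step 4
Reactants: 4 methyl (S)-5-(tert-butyldiphenylsilyloxy)-3-methylpentanoate
Product: 5 (R)-5-(tert-butyldiphenylsilyloxy)-3-methylpentan-1-ol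
Conditions: iBu2AlH (2.5 equiv), CH2Cl2, −78 to 0 °C; Rochelle salt
Reagents that add atoms: none
Why: Hydride reduction of the ester to the primary alcohol (C11).

Step 5
Reactants: 5 (R)-5-(tert-butyldiphenylsilyloxy)-3-methylpentan-1-ol
Product: 6 (S)-(5-bromo-3-methylpentoxy)(tert-butyl)diphenylsilane
Conditions: CBr4, PPh3, CH2Cl2, 0 °C
Reagents that add atoms: tetrabromomethane BrC(Br)(Br)Br
Why: Appel bromination of the primary alcohol gives the C11 electrophile for Grignard formation.

Step 6
Reactants: 7 propanal; 8 but-3-en-2-one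
Product: 9 (S)-2-methyl-5-oxohexanal
Conditions: (R)-2-[methoxy(diphenyl)methyl]pyrrolidine (5 mol %), ethyl 3,4-dihydroxybenzoate (20 mol %), neat, 4 °C
Reagents that add atoms: none
Why: Enamine-catalysed asymmetric Michael addition of the aldehyde to the vinyl ketone, in which the diarylmethyl group shields one face of the (E)-enamine, sets the future C8.

Step 7
Reactants: 9 (S)-2-methyl-5-oxohexanal
Product: 10 (S)-4-methylcyclohex-2-en-1-one
Conditions: KOH (0.1 M aq), Bu4NOH (cat.), Et2O–THF, reflux
Reagents that add atoms: none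
Why: Intramolecular aldol condensation of the methyl ketone onto the aldehyde closes ring B, and the stereocentre becomes the non-enolisable γ-carbon of the enone once the ring has formed.

Step 8
Reactants: 10 (S)-4-methylcyclohex-2-en-1-one
Product: 11 [(3R,4S)-3,4-dimethylcyclohexen-1-yl]oxytrimethylsilane
Conditions: MeLi (2 equiv), CuI, Et2O, 0 °C; then 10, Me3SiCl, Et3N, −78 °C
Reagents that add atoms: lithium dimethylcuprate [Li+].C[Cu-]C; chlorotrimethylsilane C[Si](C)(C)Cl
Why: Cuprate conjugate addition brings in the C20 methyl and the enolate is silylated in situ; the new centre (trans to the C8 methyl) is removed again in step 9.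

Step 9
Reactants: 11 [(3R,4S)-3,4-dimethylcyclohexen-1-yl]oxytrimethylsilane
Product: 12 (S)-3,4-dimethylcyclohex-2-en-1-one
Conditions: Pd(OAc)2 (10 mol %), O2 (1 atm), DMSO, rt
Reagents that add atoms: none
Why: Saegusa–Ito dehydrogenation of the silyl enol ether regiospecifically restores the enone, now with the C9 methyl in place.

Step 10
Reactants: 13 ethyl vinyl ether; 14 benzeneselenenyl chloride
Product: 16 2-(phenylselanyl)acetaldehyde, via α-chloro ether 15 (not isolated)
Conditions: CH2Cl2, −78 °C; then H2O, NaHCO3, rt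
Reagents that add atoms: water O
Why: Electrophilic selenenylation of the enol ether by PhSeCl followed by hydrolysis of the α-chloro ether gives the α-seleno aldehyde used as a vinyl cation equivalent (C1–C2).

Step 11
Reactants: 17 2-bromoprop-2-en-1-ol
Product: 18 (2-bromoprop-2-enoxy)(tert-butyl)dimethylsilane
Conditions: t-BuMe2SiCl, imidazole, CH2Cl2, rt
Reagents that add atoms: tert-butyl(chloro)dimethylsilane CC(C)(C)[Si](C)(C)Cl
Why: Silyl ether protection of the allylic alcohol (C18) so that the bromide can be lithiated in step 14.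

Step 12
Reactants: 6 (S)-(5-bromo-3-methylpentoxy)(tert-butyl)diphenylsilane; 12 (S)-3,4-dimethylcyclohex-2-en-1-one; 16 2-(phenylselanyl)acetaldehyde
Product: 21 (2R,3R,4S)-2-[1-hydroxy-2-(phenylselanyl)ethyl]-3,4-dimethyl-3-[(3R)-5-(tert-butyldiphenylsilyloxy)-3-methylpentyl]cyclohexanone (C1 carbinol epimers), via Grignard reagent 19 (not isolated), via bromomagnesium enolate 20 (not isolated)
Conditions: Mg, THF (6 to 19); CuBr·SMe2 (10 mol %), THF, −40 °C, then 12; then 16, −78 to 0 °C; aq NH4Cl
Reagents that add atoms: none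
Why: Copper-catalysed conjugate addition of the Grignard reagent anti to the C8 methyl sets the C9 quaternary centre (C17 and C20 cis), and the regiodefined enolate is trapped at C10 by aldol addition; on warming, the chelated aldolate should equilibrate so that the new side chain sits equatorial, trans to the C9 chain (10α-H), while the carbinol centre is left uncontrolled because step 13 destroys it.

Step 13
Reactants: 21 (2R,3R,4S)-2-[1-hydroxy-2-(phenylselanyl)ethyl]-3,4-dimethyl-3-[(3R)-5-(tert-butyldiphenylsilyloxy)-3-methylpentyl]cyclohexanone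
Product: 23 (2S,3R,4S)-2-ethenyl-3,4-dimethyl-3-[(3R)-5-(tert-butyldiphenylsilyloxy)-3-methylpentyl]cyclohexanone, via C1 mesylate 22 (not isolated)
Conditions: MeSO2Cl, Et3N, CH2Cl2, 0 °C
Reagents that add atoms: none
Why: Reductive elimination of a β-hydroxy selenide (mesylation, selenium-assisted ionisation, loss of PhSe+) completes the α-vinylation of the ketone without touching C10.

Step 14
Reactants: 18 (2-bromoprop-2-enoxy)(tert-butyl)dimethylsilane; 23 (2S,3R,4S)-2-ethenyl-3,4-dimethyl-3-[(3R)-5-(tert-butyldiphenylsilyloxy)-3-methylpentyl]cyclohexanone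
Product: 26 (1R,2S,3R,4S)-1-[3-(tert-butyldimethylsilyloxy)prop-1-en-2-yl]-2-ethenyl-3,4-dimethyl-3-[(3R)-5-(tert-butyldiphenylsilyloxy)-3-methylpentyl]cyclohexan-1-ol, via alkenyllithium 24 (not isolated), via alkenylcerium dichloride 25 (not isolated)
Conditions: 18, t-BuLi (2 equiv), Et2O, −78 °C; CeCl3, THF, −78 °C; then 23, −78 to −40 °C; aq NH4Cl
Reagents that add atoms: none
Why: Bromine–lithium exchange and 1,2-addition of the weakly basic organocerium reagent to the enolisable ketone from the equatorial α-face (the β-face is blocked by the axial C20 methyl) should give the trans-1-alkenyl-2-vinylcyclohexanol with 5β-OH.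

Step 15
Reactants: 26 (1R,2S,3R,4S)-1-[3-(tert-butyldimethylsilyloxy)prop-1-en-2-yl]-2-ethenyl-3,4-dimethyl-3-[(3R)-5-(tert-butyldiphenylsilyloxy)-3-methylpentyl]cyclohexan-1-ol
Product: 27 (1R,2S,3R,4S)-2-ethenyl-1-(3-hydroxyprop-1-en-2-yl)-3,4-dimethyl-3-[(3R)-5-(tert-butyldiphenylsilyloxy)-3-methylpentyl]cyclohexan-1-ol
Conditions: HF·pyridine, pyridine, THF, 0 °C
Reagents that add atoms: none
Why: Selective fluoride cleavage of the primary TBS ether in the presence of the more robust TBDPS ether frees the C18 hydroxyl, which must be an alkoxide in step 16.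

Step 16
Reactants: 27 (1R,2S,3R,4S)-2-ethenyl-1-(3-hydroxyprop-1-en-2-yl)-3,4-dimethyl-3-[(3R)-5-(tert-butyldiphenylsilyloxy)-3-methylpentyl]cyclohexan-1-ol
Product: 31 (4S,8S,9R,13R)-18-acetoxy-15-(tert-butyldiphenylsilyloxy)-5,10-secohalim-1(10)E-en-5-one, via dipotassium dialkoxide 28 (not isolated), via ring-expanded enolate alkoxide 29 (not isolated), via potassium aldolate 30 (not isolated)
Conditions: KN(SiMe3)2 (2.2 equiv), 18-crown-6, THF, 0 to 40 °C; then −78 °C, MeI (1.1 equiv); then Ac2O (3 equiv), −78 to 0 °C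
Reagents that add atoms: iodomethane CI; acetic anhydride CC(=O)OC(C)=O
Why: Anionic oxy-Cope ring expansion of the trans-diequatorial dialkenylcyclohexanolate through a chair transition state breaks C5–C10 and forms C2–C3, giving the (E)-cyclodec-5-enone as its C4 enolate; the C18 alkoxide cannot leave, so the enolate survives and is C-methylated from its peripheral face, which should set C4 (4α-CH2O, 4β-CH3) by relay of the C5/C10 configuration, and Ac2O then caps the alkoxide before retro-aldol can occur.

Step 17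
Reactants: 31 (4S,8S,9R,13R)-18-acetoxy-15-(tert-butyldiphenylsilyloxy)-5,10-secohalim-1(10)E-en-5-one
Product: 33 (4S,8S,9R,13R)-18-acetoxy-15-(tert-butyldiphenylsilyloxy)-5,10-secohalima-1(10)E,5-dien-5-yl trifluoromethanesulfonate (triflate cis to C7), via potassium enolate 32 (not isolated)
Conditions: KN(SiMe3)2 (1.05 equiv), THF, −78 °C; then PhNTf2, −78 to −20 °C
Reagents that add atoms: N-phenylbis(trifluoromethanesulfonimide) O=S(=O)(N(c1ccccc1)S(=O)(=O)C(F)(F)F)C(F)(F)F
Why: Kinetic enolisation and O-triflation; C4 is quaternary so only C6 can be deprotonated, the C4–C5–C6–C7 array is antiperiplanar in the ring as formed and a tert-alkyl ketone favours the enolate with oxygen cis to the α-substituent, so the triflate should end up cis to C7, and the ketone is deprotonated in preference to the less acidic acetate at −78 °C.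

Step 18
Reactants: 33 (4S,8S,9R,13R)-18-acetoxy-15-(tert-butyldiphenylsilyloxy)-5,10-secohalima-1(10)E,5-dien-5-yl trifluoromethanesulfonate
Product: 34 (4R,8S,9R,10S,13R)-18-acetoxy-15-(tert-butyldiphenylsilyloxy)halima-1,5-diene
Conditions: Pd(PPh3)4 (10 mol %), Et3N (3 equiv), MeCN, 70 °C
Reagents that add atoms: none
Why: Proposed new method: zerovalent palladium inserts into the C5–OTf bond, the cationic C5-alkenylpalladium (divalent) binds the (E)-C1=C10 alkene lying across the ten-membered ring, syn-carbopalladation forms C5–C10 and puts palladium on C1, and syn β-hydride loss toward C2 followed by deprotonation of the palladium hydride by Et3N returns the catalyst; a transannular Heck reaction of a cyclodecadienyl triflate has not been shown, the closest known chemistry being intramolecular Heck cyclisations of alkenyl triflates and transannular cation–olefin and carbonyl–ene closures of cyclodecadienes. Ring B closes in the 6-exo-trig mode (tether C6–C9, C1 left outside the ring) and ring A in the 6-endo-trig mode (tether C4–C2), both in the same migratory insertion. The new stereocentre C10 is set by the face of C1=C10 that meets C5: in the chair-like fold of C5–C10 that keeps the C8 methyl and the C9 side chain equatorial, which is the fold in which the ring was made in step 16, C1 is pseudo-equatorial and C5 should bond cis to the C9 chain, giving 10α-H. The step needs (a) the triflate cis to C7, secured in step 17, (b) bonding of C5 to C10 only, secured by the 1,6-relation of the two alkenes across the ring, and (c) β-hydride loss away from C10, secured by the E geometry, which leaves H10 anti to palladium after syn addition. Migration of the new disubstituted alkene within ring A would be harmless because step 19 saturates it.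

Step 19
Reactants: 34 (4R,8S,9R,10S,13R)-18-acetoxy-15-(tert-butyldiphenylsilyloxy)halima-1,5-diene
Product: 35 (4R,8S,9R,10S,13R)-18-acetoxy-15-(tert-butyldiphenylsilyloxy)halim-5-ene
Conditions: 2-nitrobenzenesulfonylhydrazide, Et3N, CH2Cl2, rt
Reagents that add atoms: none
Why: Diimide reduction transfers H2 concertedly to the unhindered cis-disubstituted C1=C2 alkene and should leave the trisubstituted C5=C6 alkene, flanked by the quaternary C4, untouched.

Step 20
Reactants: 35 (4R,8S,9R,10S,13R)-18-acetoxy-15-(tert-butyldiphenylsilyloxy)halim-5-ene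
Product: 36 (4R,8S,9R,10S,13R)-18-acetoxyhalim-5-en-15-ol
Conditions: Bu4NF, AcOH (1:1), THF, rt
Reagents that add atoms: none
Why: Buffered fluoride desilylation removes the TBDPS group while the acetate is kept.

Step 21
Reactants: 36 (4R,8S,9R,10S,13R)-18-acetoxyhalim-5-en-15-ol
Product: 38 (4R,8S,9R,10S,13R)-18-acetoxyhalim-5-en-15-oic acid, via aldehyde 37 (not isolated)
Conditions: TEMPO (20 mol %), PhI(OAc)2 (2.2 equiv), MeCN–H2O (1:1), rt
Reagents that add atoms: water O
Why: Oxoammonium-mediated oxidation of the primary alcohol through the aldehyde hydrate gives the carboxylic acid under conditions that tolerate the acetate and the trisubstituted alkene.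

**Compound list**

1 | 3-methylglutaric anhydride | CC1CC(=O)OC(=O)C1 | starting material
2 | (S)-5-methoxy-3-methyl-5-oxopentanoic acid | COC(=O)C[C@@H](C)CC(=O)O | intermediate
3 | methyl (S)-5-hydroxy-3-methylpentanoate | COC(=O)C[C@@H](C)CCO | intermediate
4 | methyl (S)-5-(tert-butyldiphenylsilyloxy)-3-methylpentanoate | COC(=O)C[C@@H](C)CCO[Si](c1ccccc1)(c1ccccc1)C(C)(C)C | intermediate
5 | (R)-5-(tert-butyldiphenylsilyloxy)-3-methylpentan-1-ol | OCC[C@@H](C)CCO[Si](c1ccccc1)(c1ccccc1)C(C)(C)C | intermediate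
6 | (S)-(5-bromo-3-methylpentoxy)(tert-butyl)diphenylsilane | BrCC[C@@H](C)CCO[Si](c1ccccc1)(c1ccccc1)C(C)(C)C | intermediate
7 | propanal | CCC=O | starting material
8 | but-3-en-2-one | CC(=O)C=C | starting material
9 | (S)-2-methyl-5-oxohexanal | CC(=O)CC[C@H](C)C=O | intermediate
10 | (S)-4-methylcyclohex-2-en-1-one | O=C1CC[C@H](C)C=C1 | intermediate
11 | [(3R,4S)-3,4-dimethylcyclohexen-1-yl]oxytrimethylsilane | C[Si](C)(C)OC1=C[C@H](C)[C@@H](C)CC1 | intermediate
12 | (S)-3,4-dimethylcyclohex-2-en-1-one | O=C1CC[C@H](C)C(C)=C1 | intermediate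
13 | ethyl vinyl ether | C=COCC | starting material
14 | benzeneselenenyl chloride | Cl[Se]c1ccccc1 | starting material
15 | (2-chloro-2-ethoxyethyl)selanylbenzene | CCOC(Cl)C[Se]c1ccccc1 | intermediate
16 | 2-(phenylselanyl)acetaldehyde | O=CC[Se]c1ccccc1 | intermediate
17 | 2-bromoprop-2-en-1-ol | OCC(Br)=C | starting material
18 | (2-bromoprop-2-enoxy)(tert-butyl)dimethylsilane | C=C(Br)CO[Si](C)(C)C(C)(C)C | intermediate
19 | [(3S)-5-(tert-butyldiphenylsilyloxy)-3-methylpentyl]magnesium bromide | Br[Mg]CC[C@@H](C)CCO[Si](c1ccccc1)(c1ccccc1)C(C)(C)C | intermediate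
20 | bromomagnesium (3R,4S)-3,4-dimethyl-3-[(3R)-5-(tert-butyldiphenylsilyloxy)-3-methylpentyl]cyclohexen-1-olate | Br[Mg]OC1=C[C@](C)(CC[C@@H](C)CCO[Si](c2ccccc2)(c2ccccc2)C(C)(C)C)[C@@H](C)CC1 | intermediate
21 | (2R,3R,4S)-2-[1-hydroxy-2-(phenylselanyl)ethyl]-3,4-dimethyl-3-[(3R)-5-(tert-butyldiphenylsilyloxy)-3-methylpentyl]cyclohexanone (carbinol epimers) | O=C1CC[C@H](C)[C@@](C)(CC[C@@H](C)CCO[Si](c2ccccc2)(c2ccccc2)C(C)(C)C)[C@@H]1C(O)C[Se]c1ccccc1 | intermediate
22 | methanesulfonate of 21 at the side-chain carbinol | O=C1CC[C@H](C)[C@@](C)(CC[C@@H](C)CCO[Si](c2ccccc2)(c2ccccc2)C(C)(C)C)[C@@H]1C(OS(C)(=O)=O)C[Se]c1ccccc1 | intermediate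
23 | (2S,3R,4S)-2-ethenyl-3,4-dimethyl-3-[(3R)-5-(tert-butyldiphenylsilyloxy)-3-methylpentyl]cyclohexanone | O=C1CC[C@H](C)[C@@](C)(CC[C@@H](C)CCO[Si](c2ccccc2)(c2ccccc2)C(C)(C)C)[C@@H]1C=C | intermediate
24 | [3-(tert-butyldimethylsilyloxy)prop-1-en-2-yl]lithium | [Li]C(=C)CO[Si](C)(C)C(C)(C)C | intermediate
25 | dichloro[3-(tert-butyldimethylsilyloxy)prop-1-en-2-yl]cerium | Cl[Ce](Cl)C(=C)CO[Si](C)(C)C(C)(C)C | intermediate
26 | (1R,2S,3R,4S)-1-[3-(tert-butyldimethylsilyloxy)prop-1-en-2-yl]-2-ethenyl-3,4-dimethyl-3-[(3R)-5-(tert-butyldiphenylsilyloxy)-3-methylpentyl]cyclohexan-1-ol | O[C@]1(C(=C)CO[Si](C)(C)C(C)(C)C)CC[C@H](C)[C@@](C)(CC[C@@H](C)CCO[Si](c2ccccc2)(c2ccccc2)C(C)(C)C)[C@@H]1C=C | intermediate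
27 | (1R,2S,3R,4S)-2-ethenyl-1-(3-hydroxyprop-1-en-2-yl)-3,4-dimethyl-3-[(3R)-5-(tert-butyldiphenylsilyloxy)-3-methylpentyl]cyclohexan-1-ol | O[C@]1(C(=C)CO)CC[C@H](C)[C@@](C)(CC[C@@H](C)CCO[Si](c2ccccc2)(c2ccccc2)C(C)(C)C)[C@@H]1C=C | intermediate
28 | dipotassium dialkoxide of 27 | [K+].[K+].[O-][C@]1(C(=C)C[O-])CC[C@H](C)[C@@](C)(CC[C@@H](C)CCO[Si](c2ccccc2)(c2ccccc2)C(C)(C)C)[C@@H]1C=C | intermediate
29 | dipotassium (8S,9R,13R)-15-(tert-butyldiphenylsilyloxy)-5,10-secohalima-1(10)E,4-diene-5,18-diolate | [K+].[K+].[O-]C/C1=C(/[O-])CC[C@H](C)[C@@](C)(CC[C@@H](C)CCO[Si](c2ccccc2)(c2ccccc2)C(C)(C)C)/C=C/CC1 | intermediate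
30 | potassium (4S,8S,9R,13R)-15-(tert-butyldiphenylsilyloxy)-5-oxo-5,10-secohalim-1(10)E-en-18-olate | [K+].[O-]C[C@]1(C)CC/C=C/[C@](C)(CC[C@@H](C)CCO[Si](c2ccccc2)(c2ccccc2)C(C)(C)C)[C@@H](C)CCC1=O | intermediate
31 | (4S,8S,9R,13R)-18-acetoxy-15-(tert-butyldiphenylsilyloxy)-5,10-secohalim-1(10)E-en-5-one | CC(=O)OC[C@]1(C)CC/C=C/[C@](C)(CC[C@@H](C)CCO[Si](c2ccccc2)(c2ccccc2)C(C)(C)C)[C@@H](C)CCC1=O | intermediate
32 | potassium C5 enolate of 31 (oxygen cis to C7) | [K+].CC(=O)OC[C@]1(C)CC/C=C/[C@](C)(CC[C@@H](C)CCO[Si](c2ccccc2)(c2ccccc2)C(C)(C)C)[C@@H](C)C/C=C1\[O-] | intermediate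
33 | (4S,8S,9R,13R)-18-acetoxy-15-(tert-butyldiphenylsilyloxy)-5,10-secohalima-1(10)E,5-dien-5-yl trifluoromethanesulfonate | CC(=O)OC[C@]1(C)CC/C=C/[C@](C)(CC[C@@H](C)CCO[Si](c2ccccc2)(c2ccccc2)C(C)(C)C)[C@@H](C)C/C=C1\OS(=O)(=O)C(F)(F)F | intermediate
34 | (4R,8S,9R,10S,13R)-18-acetoxy-15-(tert-butyldiphenylsilyloxy)halima-1,5-diene | CC(=O)OC[C@]1(C)CC=C[C@@H]2C1=CC[C@H](C)[C@@]2(C)CC[C@@H](C)CCO[Si](c3ccccc3)(c3ccccc3)C(C)(C)C | intermediate
35 | (4R,8S,9R,10S,13R)-18-acetoxy-15-(tert-butyldiphenylsilyloxy)halim-5-ene | CC(=O)OC[C@]1(C)CCC[C@@H]2C1=CC[C@H](C)[C@@]2(C)CC[C@@H](C)CCO[Si](c3ccccc3)(c3ccccc3)C(C)(C)C | intermediate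
36 | (4R,8S,9R,10S,13R)-18-acetoxyhalim-5-en-15-ol | CC(=O)OC[C@]1(C)CCC[C@@H]2C1=CC[C@H](C)[C@@]2(C)CC[C@@H](C)CCO | intermediate
37 | (4R,8S,9R,10S,13R)-18-acetoxyhalim-5-en-15-al | CC(=O)OC[C@]1(C)CCC[C@@H]2C1=CC[C@H](C)[C@@]2(C)CC[C@@H](C)CC=O | intermediate
38 | (4R,8S,9R,10S,13R)-18-acetoxyhalim-5-en-15-oic acid | CC(=O)OC[C@]1(C)CCC[C@@H]2C1=CC[C@H](C)[C@@]2(C)CC[C@@H](C)CC(=O)O | target

**Count and risks**

Total step count: 21. Longest linear sequence: 15 steps (steps 1–5 and 12–21).

Step 18 (transannular Heck). The vinylpalladium may fail to reach C1=C10 and be reduced instead, the insertion may take the other face of the alkene, or β-hydride loss may run toward C10 and give the conjugated 1(10),5-diene. The fallback forms the same C5–C10 bond by known transannular chemistry. It sets out from ketone 31: Me2AlCl in CH2Cl2 at −78 °C should promote the transannular carbonyl–ene reaction of the (E)-cyclodec-5-enone (C5 bonds to C10, a C2 hydrogen moves to oxygen), giving (13R)-18-acetoxy-15-(tert-butyldiphenylsilyloxy)-10α-halim-1-en-5β-ol F1 through the same chair-like fold. Syn-dehydration with the Burgess reagent can only use a C6 hydrogen, because H10 is anti to the 5β-hydroxyl and C4 is quaternary, and so gives C5=C6. The fallback comes back to the route at 34.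

Step 16 (oxy-Cope/methylation/acetylation). After C-methylation the potassium aldolate may lose formaldehyde by retro-aldol, the primary alkoxide may be O-methylated, or proton transfer may scramble the hindered enolate before it is alkylated. The fallback brings in C19 without an alkylation. It sets out from diol 27: the same ring expansion is quenched with Me3SiCl to give the bis-silyl compound (8S,9R,13R)-5,18-bis(trimethylsilyloxy)-15-(tert-butyldiphenylsilyloxy)-5,10-secohalima-1(10)E,4-diene F2. Simmons–Smith cyclopropanation (Et2Zn, CH2I2) of the electron-rich silyl enol ether from its peripheral face gives the siloxycyclopropane F3. K2CO3 in MeOH opens the cyclopropanol to the α-methyl ketone and frees the primary alcohol, giving (4S,8S,9R,13R)-18-hydroxy-15-(tert-butyldiphenylsilyloxy)-5,10-secohalim-1(10)E-en-5-one F4. Acetylation (Ac2O, pyridine, DMAP) returns to the route at 31.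

Step 14 (addition of the 2-lithioallyl ether). The alkenylmetal may lose silyloxide to give allene before it adds, or it may remove the doubly activated C10 hydrogen of the vinyl ketone instead of attacking the hindered carbonyl. The fallback uses a robust nucleophile and introduces the C18 oxygen afterwards. It sets out from ketone 23: isopropenylmagnesium bromide with CeCl3 should add from the same α-face to give (1R,2S,3R,4S)-2-ethenyl-3,4-dimethyl-1-(prop-1-en-2-yl)-3-[(3R)-5-(tert-butyldiphenylsilyloxy)-3-methylpentyl]cyclohexan-1-ol F5. Allylic hydroxylation of the isopropenyl methyl with catalytic SeO2 and t-BuOOH (the 1,1-disubstituted alkene reacts before the vinyl group and C5 carries no hydrogen) returns to the route at diol 27, which also makes steps 11 and 15 unnecessary.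

Further compounds
F1 | step 18 | (13R)-18-acetoxy-15-(tert-butyldiphenylsilyloxy)-10α-halim-1-en-5β-ol | CC(=O)OC[C@]1(C)CC=C[C@@H]2[C@]1(O)CC[C@H](C)[C@@]2(C)CC[C@@H](C)CCO[Si](c3ccccc3)(c3ccccc3)C(C)(C)C
F2 | step 16 | (8S,9R,13R)-5,18-bis(trimethylsilyloxy)-15-(tert-butyldiphenylsilyloxy)-5,10-secohalima-1(10)E,4-diene | C[Si](C)(C)OC/C1=C(/O[Si](C)(C)C)CC[C@H](C)[C@@](C)(CC[C@@H](C)CCO[Si](c2ccccc2)(c2ccccc2)C(C)(C)C)/C=C/CC1
F3 | step 16 | siloxycyclopropane from F2 (C19 methylene bridging C4 and C5 on the peripheral face) | C[Si](C)(C)OC[C@@]12C[C@@]1(O[Si](C)(C)C)CC[C@H](C)[C@@](C)(CC[C@@H](C)CCO[Si](c3ccccc3)(c3ccccc3)C(C)(C)C)/C=C/CC2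
F4 | step 16 | (4S,8S,9R,13R)-18-hydroxy-15-(tert-butyldiphenylsilyloxy)-5,10-secohalim-1(10)E-en-5-one | OC[C@]1(C)CC/C=C/[C@](C)(CC[C@@H](C)CCO[Si](c2ccccc2)(c2ccccc2)C(C)(C)C)[C@@H](C)CCC1=O
F5 | step 14 | (1R,2S,3R,4S)-2-ethenyl-3,4-dimethyl-1-(prop-1-en-2-yl)-3-[(3R)-5-(tert-butyldiphenylsilyloxy)-3-methylpentyl]cyclohexan-1-ol | O[C@]1(C(C)=C)CC[C@H](C)[C@@](C)(CC[C@@H](C)CCO[Si](c2ccccc2)(c2ccccc2)C(C)(C)C)[C@@H]1C=C
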